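The readings were computed with made-up constants; scatter was added.

**One-step world.** In a one-step world, substrate and reagent give target and isomer side by side, so the share of target in target plus isomer stays put as the hours pass. The bench habit follows: read the share once and carry it to the next flask.

in all of them: free catalyst 32 mM

| flask | substrate | reagent | capture agent | temperature | remark | time |
|---|---|---|---|---|---|---|
| green | 0.32 M | 0.224 M | 6.4 mM | 95 °C | run made earlier |  |
| amber | 0.32 M | 0.11 M | 6.4 mM | 110 °C | run made earlier |  |
| red | 0.32 M | 0.45 M | 6.4 mM | 95 °C | run made earlier |  |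
| blue | 0.48 M | 0.224 M | 6.4 mM | 110 °C | run made earlier |  |
| Monday's | 0.32 M | 0.224 M | 6.40 mM | 110 °C | everything together at the start | 6.0 h |
| Thursday's | 0.32 M | 0.224 M (fed, over 2.5 h) | 6.40 mM | 110 °C | all else is in the flask from the start; the feed brings no volume worth counting | 6.0 h |
| Wednesday's | 0.32 M | 0.224 M (in portions, 2, over 2.5 h) | 6.40 mM | 110 °C | first portion at the start, last at 2.5 h | 6.0 h |
| Friday's | 0.32 M (fed, over 2.5 h) | 0.224 M | 6.40 mM |  | the addition at 90 °C, then warmed to 110 °C; the feed brings no volume worth counting | 6.0 h |

| run | time / h | target / % | isomer of the product / % |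
|---|---|---|---|
| green | 0.500 | 1 | 0 |
| green | 1.00 | 1 | 2 |
| green | 2.00 | 3 | 2 |
| green | 3.00 | 9 | 3 |
| green | 4.00 | 7 | 5 |
| green | 8.00 | 13 | 10 |
| amber | 0.833 | 1 | 0 |
| amber | 1.50 | 1 | 2 |
| amber | 2.50 | 6 | 4 |
| amber | 3.00 | 7 | 3 |
| amber | 4.00 | 9 | 5 |
| amber | 5.00 | 10 | 7 |
| red | 2.00 | 6 | 0 |
| red | 3.00 | 8 | 2 |
| red | 5.00 | 12 | 9 |
| red | 6.00 | 14 | 9 |
| red | 8.00 | 17 | 14 |
| red | 10.0 | 19 | 22 |
| blue | 1.00 | 1 | 5 |
| blue | 2.00 | 8 | 5 |
| blue | 3.00 | 9 | 6 |
| blue | 4.00 | 12 | 11 |
| blue | 5.00 | 11 | 10 |

(standard deviation of a reading: 1.5 percentage points)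

* which flask leads in share of target in target plus isomer of the product ("all alike" within 1.5 percentage points) (Monday's / Thursday's / Wednesday's / Friday's / all alike)
* share of target in target plus isomer of the product at the end, Monday's
* share of target in target plus isomer of the product at the end, Thursday's
* share of target in target plus isomer of the product at the end, Wednesday's
* share of target in target plus isomer of the product at the end, Friday's

- the numbers in the tables scatter by 1.5 percentage points (one standard deviation)

**Where it stopped.** I tried that habit first: the last green reading gives a share of 56.5%, which it carries to Monday's, Thursday's, Wednesday's and Friday's alike. But I then read ρ, isomer per target, in the red run: 0.250 at 3.00 h and 1.16 at 10.0 h, a factor of 4.63 in readings that scatter. A constant ratio does not fit those two readings. So I followed one molecule, supposing that it is target first and that each hour it stays brings a new chance of turning into isomer.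

**Isomer clock.** I therefore took c, the rise of ρ per hour, as the isomer clock, with the share as 1/(1+ρ). Pooling the last amber and blue readings at 110 °C gave 0.162 /h. Pooling green and red at 8.00 h gave 0.100 /h at 95 °C, which is warmer than Friday's addition, so I took it as too fast for those hours.

Monday's then came to 50.7%. Friday's, with 2.5 h on the cooler clock and the rest on the hot one, came to 55.0%. Thursday's and Wednesday's keep their hot hours, so I put them near Monday's.

**The forecast.** It named Thursday's as leader, with Monday's 54%, Thursday's 57%, Wednesday's 56% and Friday's 55%, and called this “a weak lead for Thursday's, only just beyond the noise”. My reckoning differed: it put Friday's first.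

**The flasks.** Friday's led with 55.3%, against Monday's 47.8%, Thursday's 50.3% and Wednesday's 50.9%.

    target + free catalyst ⇌ isomer of the product + free catalyst, rate k1*[free catalyst]*[target] forward; the back reaction follows from the equilibrium constant (K = 1.95, k = 0.435 /M/min, Ea = 76.0 kJ/mol, ΔH = −36.0 kJ/mol)
    reagent + catalyst intermediate → free catalyst + target (k = 0.308 /M/min, Ea = 63.0 kJ/mol)
    substrate + free catalyst → free catalyst + open intermediate (k = 0.610 /M/min, Ea = 69.0 kJ/mol)
    free catalyst + open intermediate ⇌ catalyst intermediate (K = 2.25 /M, k = 0.210 /M/min, Ea = 77.0 kJ/mol, ΔH = −38.0 kJ/mol)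
    open intermediate + capture agent → trapped intermediate (k = 0.00446 /M/min, Ea = 96.0 kJ/mol)
    free catalyst → spent catalyst (k = 0.00159 /min, Ea = 123 kJ/mol)
    (constants at 110 °C)

**The neighbour.** I ran the clock on Friday's flask left until 15 h. It gave ρ of 2.27, so a share of 30.5%, and that ρ stands above the equilibrium constant 1.95 of the step between target and isomer at 110 °C. The flask gave 39.3%, a ρ of 1.54. Friday's itself, left until 60.0 h, stood at 35.8%.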